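The precatalyst is where I start: the partner turns it into the catalyst, and the catalyst then carries both substrates to their products.

common to all: left-handed substrate 0.38 M; right-handed substrate 0.38 M

| run | partner | precatalyst | remark |
|---|---|---|---|
| south-east | 0.57 M | 5.3 mM | run made earlier |
| south | 0.57 M | 8.4 mM | run made earlier |
| south-west | 1.1 M | 3.8 mM | run made earlier |
| flask | 0.570 M | 3.8 mM |  |

| run | time / h | left-handed product / % | left-handed substrate / % |
|---|---|---|---|
| south-east | 0.250 | 0.3 | 49.4 |
| south-east | 0.833 | 3.9 | 47.3 |
| south-east | 1.33 | 6.4 | 45.2 |
| south-east | 2.50 | 11.1 | 37.9 |
| south-east | 3.00 | 13.3 | 36.8 |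
| south | 0.667 | 2.8 | 46.5 |
| south | 1.33 | 8.3 | 41.4 |
| south | 2.00 | 12.5 | 36.1 |
| south | 2.50 | 16.1 | 34.3 |
| south | 3.00 | 18.9 | 31.3 |
| south-west | 0.667 | 4.4 | 46.0 |
| south-west | 1.33 | 9.4 | 41.5 |
| south-west | 2.00 | 13.8 | 35.1 |
| south-west | 2.50 | 17.0 | 33.1 |
| south-west | 3.00 | 20.1 | 30.2 |

(each reading ± 0.5 percentage points)

* factor on the rate of making left-handed product when 50% of the left-handed substrate and right-handed substrate together are converted if precatalyst is charged twice over
* factor on the rate when 50% of the left-handed substrate and right-handed substrate together are converted if precatalyst is charged at 0.80 mM instead

- catalyst is single-handed; left-handed substrate and right-handed substrate are mirror images of each other, charged as a racemate, each of them at the stated concentration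
- steps under discussion: partner + catalyst + left-handed substrate -> catalyst + left-handed product; partner + catalyst + right-handed substrate -> catalyst + right-handed product; partner -> decomposition product; partner + precatalyst -> catalyst + spent reagent

I order the flask by time scale, fastest first. The start-up comes first: in the south run, the line through the first two readings of left-handed product meets zero at 0.329 h, a rough reading. Steady making comes next. Between 1.33 h and 3.00 h, the south run gains 11 percentage points and the south-east run 6.9 points, a ratio of 1.54 against 1.58 in precatalyst. I therefore read the rate in these two runs as proportional to the precatalyst charged.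

Scaled by precatalyst to the flask, the south-east slope is 0.0296 /h of the two substrates charged. Held steady, that slope brings left-handed product to a quarter of the two substrates charged in about 8.44 h, much longer than the start-up, so I count the precatalyst as turned into catalyst by then. In the flask the partner is the limiting reagent, with 0.570 M against 0.760 M of the two substrates together, and at 50% conversion I put [partner] near 0.190 M. Last on my ladder stands the decomposition of the partner, for which I read no rate from these runs, so I leave it out of my reckoning. I freeze the composition at that conversion, which leaves the load factor, the new precatalyst charge over 3.8 mM: 0.211 for 0.80 mM and 2 for doubling.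

The forecast gives 2.2 for doubling, above my figure, and 0.12 for 0.80 mM, below it: “At 0.80 mM (about 60 h) the ideal factor of 0.21 shrinks, and partner might even run out first.”

The flask reaches the asked conversion at 14.8 h, with a rate of 0.00571 M/h of left-handed product, and the factors are 1.97 for doubling and 0.205 for 0.80 mM.

    partner + catalyst + left-handed substrate → catalyst + left-handed product (k = 53.1 /M²/h)
    partner + catalyst + right-handed substrate → catalyst + right-handed product (k = 30.5 /M²/h)
    partner → decomposition product (k = 4.53 × 10⁻⁴ /h)
    partner + precatalyst → catalyst + spent reagent (k = 2.84 /M/h)

After 40.0 h the flask holds 0.00340 M of decomposition product, far less than the 0.570 M of partner charged. Reckoned by the load factor, that rate becomes about 0.00120 M/h for a precatalyst charge of 0.80 mM, and about 0.0114 M/h for the doubled charge.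

The earlier runs and the new flask are calculated with made-up constants, and the scatter is random.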